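Amounts come first here: the solid D goes into solution as J and G grows out of what is dissolved, so you draw the dissolved amount before you draw G.

| flask | D | remark | time |
|---|---|---|---|
| Tuesday's | 0.10 M | run made earlier |  |
| Friday's | 0.15 M | run made earlier |  |
| flask | 0.20 M |  | 1.0 h |

| run | time / min | G / % | D / % |
|---|---|---|---|
| Tuesday's | 8.00 | 0 | 48.9 |
| Tuesday's | 20.0 | 2.9 | 2.0 |
| Tuesday's | 40.0 | 7.9 | 1.0 |
| Tuesday's | 60.0 | 11.6 | 0.2 |
| Friday's | 15.0 | 0 | 46.8 |
| Friday's | 30.0 | 3.9 | 20.0 |
| Friday's | 50.0 | 6.8 | 1.0 |
| Friday's | 60.0 | 10.0 | 0.4 |

(each reading ± 1 percentage point)

- a species is counted by the D in it: one E counts as two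
- given per volume of solution although it is solid: D
- steps under discussion: J -> G; 2 J <-> E; D <-> J
- at the start none of D is in solution

* how much G there is at 1.0 h, in percent of the D charged
* the change that raises the amount of G at 1.0 h, in percent of the D charged most ("none" if none brings more than 2 percentage points) (west / north / none)
* amount of G at 1.0 h, in percent of the D charged, after north

- west: doubling the dissolution coefficient of D, all else as stated
- north: doubling the solubility of D, all else as stated

In Tuesday's run, from 20.0 min on, solid D reads 2.0% or less, so nearly all of the charge is dissolved and the slope of G is the share of dissolved material that becomes G each minute, the apparent first-order constant 0.00217 min⁻¹, a reading with its scatter. Friday's second reading lies at twice the time of the first, so for filling that slows exponentially toward a level, the ratio of the dissolved amounts, less one, is the part of the gap still open after the first interval, 0.504. That gives, as readings with their scatter, a time constant 21.9 min and a level of dissolved amount 0.161 M.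

By my reckoning, the flask's charge of 0.20 M stands above that level, so the dissolved amount, [J] plus the D counted in E, starts rising at 0.00735 M min⁻¹, bends near 21.9 min and runs toward 0.161 M, while G starts flat. Its slope then rises toward 0.001747 min⁻¹ of the charge. The full level held for the whole time gives 10.5%, taking off 21.9 min as a lag gives 6.67%, and putting back the gap still open at the end gives 6.91%. West halves the time constant and gains 1.7 percentage points, less than the margin of 2 points. North doubles the level to 0.322 M, above the charge, so on the same curve the whole charge is dissolved at 21.3 min, G comes to 11.1%, and the gain of 4.2 points is more than the margin, so my choice is north.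

The forecast, which reads “dissolution that slows as solution fills”, says 7%, close to mine, and chooses north, with 11.3% after it.

The flask gives 6.90%; north adds 3.2 points, west 1.5 points, and north ends at 10.1%.

    J → G (k = 4.10 × 10⁻⁵ s⁻¹)
    2 J ⇌ E (K = 30.0 M⁻¹, k = 3.70 × 10⁻⁴ M⁻¹ s⁻¹)
    D ⇌ J, rate k3*(cs3 - [J]) while solid is left; crystals form when [J] > cs3 (solubility = 0.140 M, k = 9.60 × 10⁻⁴ s⁻¹)

The flask's answer moves by 5 points when the charge falls to 0.0646 M, and the neighbouring flask with 0.050 M lies below that. Its charge is under the level, so the same curve reaches the whole charge at 8.15 min, and the time-averaged filling then amounts to 56.2 min of full solution. With 0.00217 min⁻¹ that gives 12.2% of G, and that neighbouring flask stands at 12.3%.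

(The earlier runs and the new flask are calculated from invented constants; scatter was added.)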